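## Retrosynthetic overview

- The target is read as a tetraketide. Aromatic C5 plus side-chain C1'–C17' (Z-alkene C8'=C9', (S)-carbinol C16') are, atom for atom, C1–C18 of (9Z,17S)-17-hydroxyoleic acid. Ring atoms C1–C4 and C6 with both phenol oxygens are three acetate units.
- Key disconnection: the benzene ring itself is cut at C4–C5 (Claisen-type acylation) and C5–C6 (intramolecular aldol). This leads back to the open-chain 3,5,7-triketo ester 5, and from there to hydroxy ester 2 and the trianion of methyl 3,5-dioxohexanoate 3. The ester carbon on C6 leaves last as CO2.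
- Ester 2 carries every side-chain carbon, the Z-alkene and the stereocentre. It comes in one step from the commercial glycolipid 1 by acid methanolysis (chiral pool), so nothing in the chain is built or protected.
- Ring order: the benzene ring is the only ring and is formed in step 2; step 3 only removes the carboxyl group.

Key step: step 2

Assumption: the diacetylated C18:1 lactonic sophorolipid (17-L-hydroxy, cis-9 aglycone, i.e. 9Z,17S) is taken as a defined commercial fermentation product and recrystallised before use; methyl 3,5-dioxohexanoate and methanolic HCl are bought.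

## Route

Step 1
Reactants: 1 diacetylated lactonic sophorolipid (17-L-[(2'-O-β-D-glucopyranosyl-β-D-glucopyranosyl)oxy]-cis-9-octadecenoic acid 1',4''-lactone 6',6''-diacetate)
Product: 2 methyl (9Z,17S)-17-hydroxyoctadec-9-enoate
Conditions: HCl (1.25 M in MeOH), reflux; evaporate; hexane/H2O partition; SiO2
Reagents that add atoms: methanol, CO
Why: Acid-catalysed methanolysis (transesterification of the macrolactone and both acetates, Fischer-type transglycosidation of both β-glycosidic bonds) should release the aglycone as its methyl ester; each glycosidic bond breaks on the anomeric side, so the C17–O bond and its (S) configuration stay intact, and an isolated Z-alkene is inert to methanolic HCl as in routine fatty acid methyl ester preparation.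

Step 2
Reactants: 2 methyl (9Z,17S)-17-hydroxyoctadec-9-enoate; 3 methyl 3,5-dioxohexanoate
Product: 7 methyl 2,4-dihydroxy-6-[(8Z,16S)-16-hydroxyheptadec-8-en-1-yl]benzoate, via trilithio trianion 4 (not isolated), via triketo ester 5 (not isolated), via aldol adduct 6 (not isolated)
Conditions: 3 (3 equiv), LDA (9 equiv), THF, 0 °C, Ar; add 2 (1 equiv), 0 °C → rt; 1 M HCl, 0 °C, EtOAc extraction; crude in MeOH/aq. borate buffer (pH 9.2), rt; 1 M HCl to pH 3
Reagents that add atoms: none
Why: The terminal C6 carbanion of trianion 4, the last formed and most nucleophilic site, should undergo Claisen-type C-acylation by ester 2 (polyanion chain extension of a β,δ-diketo ester) to give tetraketide 5, the same 3,5,7-triketo ester that a type III polyketide synthase would assemble from a 17-hydroxyoleoyl starter and three malonates; the C17 hydroxyl rides along as its lithium alkoxide (one equivalent of trianion serves as base), and any ester it forms is itself an acyl donor. At pH 9 the doubly activated C2 methylene of 5 should add to the C7 ketone in a favoured 6-exo-trig intramolecular aldol reaction, and loss of water and enolisation of 6 give the aromatic ring of 7, so both ring bonds at the future C5 (C4–C5 by acylation, C5–C6 by aldol) come from this one operation. The closest known reaction type is the biomimetic aldol aromatisation of 3,5,7-triketo esters to β-resorcylates. No lasting stereocentre is created (the two sp3 centres of 6 vanish on aromatisation), and the (S) centre and the Z-alkene are spectators because the tetraketide is already at the oxidation level of the arene, so no oxidant, hydride, transition metal or strong acid is needed. The step needs C2→C7 aldol closure to win over C6→C1 Claisen closure (acylphloroglucinol), O-cyclisation (pyrones) and C8→C3 aldol closure. Mild aqueous base, a methyl ester as a poor acyl acceptor, the absence of Mg2+ and the low acidity of the singly activated C8–H should secure this.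

Step 3
Reactants: 7 methyl 2,4-dihydroxy-6-[(8Z,16S)-16-hydroxyheptadec-8-en-1-yl]benzoate
Product: 9 Hansfordiol E, via resorcylic acid 8 (not isolated)
Conditions: KOH (6 equiv), MeOH/H2O (degassed), reflux, Ar; then 2 M HCl to pH 2–3, 60 °C; SiO2
Reagents that add atoms: none
Why: Saponification followed by protodecarboxylation of the 2,4-dihydroxybenzoic acid through its ipso-protonated keto tautomer (a vinylogous β-keto acid), the standard loss of CO2 of orsellinic-type acids, should give the 5-alkylresorcinol without touching the alkene or the carbinol centre.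

## Compound list

1 | diacetylated lactonic sophorolipid (17-L-[(2'-O-β-D-glucopyranosyl-β-D-glucopyranosyl)oxy]-cis-9-octadecenoic acid 1',4''-lactone 6',6''-diacetate) | C[C@H](O[C@@H]1O[C@H](COC(C)=O)[C@@H](O)[C@H](O)[C@H]1O[C@@H]2O[C@H](COC(C)=O)[C@@H](O3)[C@H](O)[C@H]2O)CCCCCC/C=C\CCCCCCCC3=O | starting material
2 | methyl (9Z,17S)-17-hydroxyoctadec-9-enoate | C[C@H](O)CCCCCC/C=C\CCCCCCCC(=O)OC | intermediate
3 | methyl 3,5-dioxohexanoate | CC(=O)CC(=O)CC(=O)OC | starting material
4 | trilithium trianion of methyl 3,5-dioxohexanoate | [Li+].[Li+].[Li+].[CH2-]C(=O)[CH-]C(=O)[CH-]C(=O)OC | intermediate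
5 | methyl (15Z,23S)-23-hydroxy-3,5,7-trioxotetracos-15-enoate | C[C@H](O)CCCCCC/C=C\CCCCCCCC(=O)CC(=O)CC(=O)CC(=O)OC | intermediate
6 | methyl 2-hydroxy-2-[(8Z,16S)-16-hydroxyheptadec-8-en-1-yl]-4,6-dioxocyclohexane-1-carboxylate (mixture at the two ring centres) | C[C@H](O)CCCCCC/C=C\CCCCCCCC1(O)CC(=O)CC(=O)C1C(=O)OC | intermediate
7 | methyl 2,4-dihydroxy-6-[(8Z,16S)-16-hydroxyheptadec-8-en-1-yl]benzoate | C[C@H](O)CCCCCC/C=C\CCCCCCCc1cc(O)cc(O)c1C(=O)OC | intermediate
8 | 2,4-dihydroxy-6-[(8Z,16S)-16-hydroxyheptadec-8-en-1-yl]benzoic acid | C[C@H](O)CCCCCC/C=C\CCCCCCCc1cc(O)cc(O)c1C(=O)O | intermediate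
9 | Hansfordiol E, 5-[(8Z,16S)-16-hydroxyheptadec-8-en-1-yl]benzene-1,3-diol | C[C@H](O)CCCCCC/C=C\CCCCCCCc1cc(O)cc(O)c1 | target

## Step count

Total steps: 3. Longest linear sequence: 3 (1 → 2 → 7 → 9).

## Steps most likely to fail

**Step 2 (key step).** The trianion may act as a base toward the α-CH2 of ester 2 (enolisation in place of C-acylation), and the tetraketide may close the wrong way (Claisen closure or O-acylation instead of the aldol). The fallback buys the ring and joins the chain to it by a decarboxylative cross-coupling, keeping the chiral pool; it sets out from 2 and comes back to the route at 9. The hydroxyl of 2 is silylated (TBSCl, imidazole, DMF) to methyl (9Z,17S)-17-[(tert-butyldimethylsilyl)oxy]octadec-9-enoate F1. Saponification (LiOH, THF/H2O) gives (9Z,17S)-17-[(tert-butyldimethylsilyl)oxy]octadec-9-enoic acid F2. Activation (N-hydroxytetrachlorophthalimide, DIC, cat. DMAP, CH2Cl2) gives the redox-active ester 4,5,6,7-tetrachloro-1,3-dioxoisoindolin-2-yl (9Z,17S)-17-[(tert-butyldimethylsilyl)oxy]octadec-9-enoate F3. Nickel-catalysed decarboxylative Suzuki-type arylation with commercial 3,5-dimethoxyphenylboronic acid (NiCl2·6H2O, bathophenanthroline, Et3N, dioxane/DMF, 75 °C) should expel C1 as CO2 and bond C2 to the arene, giving tert-butyl{[(2S,9Z)-17-(3,5-dimethoxyphenyl)heptadec-9-en-2-yl]oxy}dimethylsilane F4. Thiolate (NaSEt, DMF, 140 °C, strictly under argon) cleaves both aryl methyl ethers to 5-[(8Z,16S)-16-[(tert-butyldimethylsilyl)oxy]heptadec-8-en-1-yl]benzene-1,3-diol F5, and TBAF in THF removes the silyl group to give 9.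

**Step 3.** Hydroxide attack on the ester carbonyl may be slow, because the carbonyl is flanked by two ortho substituents, hydrogen-bonded and deactivated in the phenolate; the electron-rich phenolate may also be oxidised by traces of air in hot alkali. The fallback cleaves the O–CH3 bond instead of the acyl carbon, without water or hydroxide; it sets out from 7 and comes back at 8. Heating 7 with LiI in pyridine (reflux, argon) should demethylate the ester by SN2 attack of iodide on the methyl group; the carboxylate corresponds to 8 after acidification and loses CO2 as in step 3 to give 9. It makes no compound outside the list (entry F0).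

**Step 1.** Cleavage of the inner glycosidic bond (aglycone–glucose) may stay incomplete, partly degraded glycolipid esters may co-elute with 2, and forcing the reaction risks slow acid-induced drift of the alkene. The fallback degrades 1 hydrolytically in two stages and isolates the free acid by extraction instead of a one-pot solvolysis; it sets out from 1 and comes back at 2. Aqueous NaOH (80 °C, then acidification) should open the lactone and remove both acetates to give (9Z,17S)-17-[(2-O-β-D-glucopyranosyl-β-D-glucopyranosyl)oxy]octadec-9-enoic acid F6, which can be recrystallised. Hydrolysis in 1 M aqueous H2SO4/dioxane at reflux should release (9Z,17S)-17-hydroxyoctadec-9-enoic acid F7, which is separated from glucose by extraction and purified via its sodium salt. Fischer esterification (MeOH, cat. H2SO4, 40 °C) returns 2.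

## Further compounds

F1 | step 2 | methyl (9Z,17S)-17-[(tert-butyldimethylsilyl)oxy]octadec-9-enoate | C[C@H](O[Si](C)(C)C(C)(C)C)CCCCCC/C=C\CCCCCCCC(=O)OC
F2 | step 2 | (9Z,17S)-17-[(tert-butyldimethylsilyl)oxy]octadec-9-enoic acid | C[C@H](O[Si](C)(C)C(C)(C)C)CCCCCC/C=C\CCCCCCCC(=O)O
F3 | step 2 | 4,5,6,7-tetrachloro-1,3-dioxoisoindolin-2-yl (9Z,17S)-17-[(tert-butyldimethylsilyl)oxy]octadec-9-enoate | C[C@H](O[Si](C)(C)C(C)(C)C)CCCCCC/C=C\CCCCCCCC(=O)ON1C(=O)c2c(Cl)c(Cl)c(Cl)c(Cl)c2C1=O
F4 | step 2 | tert-butyl{[(2S,9Z)-17-(3,5-dimethoxyphenyl)heptadec-9-en-2-yl]oxy}dimethylsilane | C[C@H](O[Si](C)(C)C(C)(C)C)CCCCCC/C=C\CCCCCCCc1cc(OC)cc(OC)c1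
F5 | step 2 | 5-[(8Z,16S)-16-[(tert-butyldimethylsilyl)oxy]heptadec-8-en-1-yl]benzene-1,3-diol | C[C@H](O[Si](C)(C)C(C)(C)C)CCCCCC/C=C\CCCCCCCc1cc(O)cc(O)c1
F0 | step 3 | none | none
F6 | step 1 | (9Z,17S)-17-[(2-O-β-D-glucopyranosyl-β-D-glucopyranosyl)oxy]octadec-9-enoic acid | C[C@H](O[C@@H]1O[C@H](CO)[C@@H](O)[C@H](O)[C@H]1O[C@@H]2O[C@H](CO)[C@@H](O)[C@H](O)[C@H]2O)CCCCCC/C=C\CCCCCCCC(=O)O
F7 | step 1 | (9Z,17S)-17-hydroxyoctadec-9-enoic acid | C[C@H](O)CCCCCC/C=C\CCCCCCCC(=O)O
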